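**Easy subtraction.** I start with the last north reading, at 6.00 min: G stands at 32% and D at 17%, so 51.0% of the G charged has gone where I cannot read it. I carry the split, the D made over the G lost by that unseen route 0.333. It is a selectivity factor between two routes for G, read with the scatter of the readings.

- north: G 0.38 M; J 0.23 M; run made earlier
- flask: G 0.38 M; J 0.456 M; time 30 min; volume of the second phase over the first 1.0

- north (time / min: D / %, G / %): 0.500: 2, 92; 0.833: 0, 82; 1.50: 4, 74; 3.00: 8, 54; 6.00: 17, 32

(each reading ± 1.5 percentage points)

- in the second phase: J; everything else is in the first
- charges count per volume of the first phase; a concentration in a rate is the amount of a species over the volume of its own phase; every rate counts per litre of the first phase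
- the earlier runs hold the two phases in the same ratio of volumes as the flask asked about

1. how much D there is at 30 min, in percent of the G charged
2. the change that raises the amount of D at 30 min, in percent of the G charged most ("none" if none brings more than 2 percentage points) (delta / gamma / none)
3. amount of D at 30 min, in percent of the G charged, after gamma

**Flask against north.** The flask has the same 0.38 M of G as the north run and twice its J. The north run lost 0.258 M of G, more than the 0.23 M of J it was charged, so I let the unseen route run without J. The north readings fall at about 0.190 min⁻¹, and at that pace I reckon 0.336% of G left in the flask at 30 min. The last north reading still shows 32% of G, whereas I reckon nearly all of the flask's G lost, so I take my D for the flask from the split. If the route to D scales with J, the split becomes 0.661, and my D is 39.7%. I have one run at one charge of J, so I leave delta against gamma open.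

**The forecast.** It gives 82% of D, delta as the best change and 90% after gamma, on this ground: “Doubling J helps in both limits, pushing D towards completion.” Its D stands 42 percentage points above mine.

**The result.** The flask gives 41.1% of D, and at that time Z holds 52.6% of the G charged. Gamma adds 4.3 points against 2.4 points for delta, so the best change is gamma, reaching 45.5%.

    X + D → L (k = 4.23 × 10⁻⁴ M⁻¹ s⁻¹)
    G + X → D (k = 0.00948 M⁻¹ s⁻¹)
    2 G → Z (k = 0.00500 M⁻¹ s⁻¹)
    X ⇌ J, rate k4*([X] - [J]/K4) per volume of the first phase (partition coefficient = 0.350, kL = 0.00148 s⁻¹)

**Split reused.** The same flask read at 8.0 min still holds 19.6% of its G. The split of 0.661 puts D at 32.0% of the G charged, and the flask holds 30.0%.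

All runs are simulated on assumed constants.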